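The easy step came first, and I wrote down what went into the four flasks for whoever took over the bench.

    second reagent + intermediate A → intermediate B (k1 = 0.832 /M/s)
    second reagent + protic impurity → quenched reagent (k2 = 59.8 /M/s)
    third reagent + intermediate B → target (k3 = 0.298 /M/s)
    intermediate B + capture agent → trapped intermediate (k4 = 2.64 /M/s)
    substrate + second reagent → side product (k5 = 0.00891 /M/s)
    substrate + partner → intermediate A (k6 = 0.680 /M/s)

| flask | substrate | partner | second reagent | third reagent | protic impurity | capture agent | time |
|---|---|---|---|---|---|---|---|
| autumn | 0.050 M | 0.0400 M | 0.125 M | 0.100 M | 1.00 mM | 0.0150 M | 40 s |
| spring | 0.050 M | 0.0600 M | 0.125 M | 0.100 M | 1.00 mM | 0.0150 M | 40 s |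
| noon | 0.050 M | 0.100 M | 0.125 M | 0.100 M | 1.00 mM | 0.0150 M | 40 s |
| winter | 0.050 M | 0.150 M | 0.125 M | 0.100 M | 1.00 mM | 0.0150 M | 40 s |

- [intermediate A] at the end for autumn, spring, noon, winter, in this order
- how that number moves from the first to the last of them (falls, then rises / rises all the way / rises, then falls / hardly changes / falls all the way)

- "hardly changes" means that all values lie within two and a half points (for a concentration: within two and a half percent of the largest)
- run time (autumn): 40 s

I read intermediate A as a tank between two clocks. Substrate filled it with the pseudo-first-order constant 0.0272 /s in autumn, and the second reagent drained it with 0.104 /s. I carried their quotient, the balance ratio r, fill constant over drain constant at the charge, 0.262 in autumn. Its zero of the scale is the symmetric case, r equal to one, which needs 0.153 M of partner. Winter stood almost there, at 0.981.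

My note said to expect substrate still feeding in autumn, where the fill half-life of 25 s is shorter than the run by a modest margin. With constants held at the charge, I reckoned 33.7% of the substrate left at the end in autumn and 1.69% in winter. The note also said not to correct the drain for the protic impurity, charged at far less than the second reagent, or the fill for the loss of substrate to side product, which by itself gives substrate a half-life of 10 min in autumn, much longer than the fill half-life. The symmetric chain gave me one point, c(intermediate A) = 0.00325 M for winter, and I took my reckoning no further.

The forecast gave 0.0048 M, 0.0061 M, 0.0067 M and 0.0063 M, so rises, then falls, with winter at twice my point. Its ground was that “at high partner the substrate is spent early and A has already decayed by 40 s”.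

The flasks gave 0.00423 M, 0.00562 M, 0.00674 M and 0.00631 M: rises, then falls. The row turned at a reading of 0.11 M of partner, which is r = 0.703, less than the symmetric charge. At the end of autumn, with 39.7% of the partner and 82.2% of the second reagent left, r taken with these concentrations in place of the charge had fallen to 0.126. Multiplied by the remaining substrate, that gives 0.00310 M against 0.00423 M, and making over use stood at 0.732. In winter the same product is 0.00219 M against 0.00631 M.

The numbers stand for no real mixture; the rest is arithmetic.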